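**Plan**
- Cuts, in retrosynthetic order: the ester C–O bonds at C7 and C9; C5–C6 (read as a 1,2-shift); C6–C7 (isopropenyl addition); the cyclobutane bond C5–C11; the Diels–Alder bonds C10–C11 and C3–C4.
- Enabling feature: in the seven-membered ring C5–C6–C7–C8–C9–C10–C11 the CMe2 carbon C6 lies between cyclobutane carbon C5 and oxygen-bearing C7. This is the pattern left when C5 shifts onto a dimethylcarbinyl cation beside a C7 carbinol of a six-membered (copaene-type) ring.
- Forward: quinone and siloxydiene give ring A (C10–C11–C1–C2–C3–C4) and ring B (C4–C5–C7–C8–C9–C10) as a cis-decalin; the cyclobutane closes third (C11 enolate on a C5 tosylate); ring B is then enlarged from six to seven members; the esters go on last.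
- Stereochemistry: C10 and C4 from the BINOL–titanium-catalysed endo cycloaddition; C9 from hydride attack on the convex face of the cis-decalin; C5 and C11 from Mitsunobu inversion followed by SN2 ring closure; C7 from Evans–Tishchenko 1,3-anti delivery from C9.

Key step: step 14

Numbering and faces: every intermediate keeps the atom numbers of the target (C1 ketone, C2=C3, bridgeheads C4 and C11, C5 cyclobutane CH, C6 CMe2, C7–C9, C10 quaternary C–Me). In the bicyclic compounds β means cis and α means trans to the C10 methyl, judged on the ring that carries the substituent.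

Assumption: the BINOL–TiCl2 Lewis acid is taken as whichever antipode delivers the enantiomer of 4 shown.

Step 1
Reactants: 1 (E)-pent-3-en-2-one
Product: 2 (E)-2-(triisopropylsilyloxy)penta-1,3-diene
Conditions: iPr3SiOTf, Et3N, Et2O, 0 °C → rt
Reagents that add atoms: triisopropylsilyl triflate, CC(C)[Si](C(C)C)(C(C)C)OS(=O)(=O)C(F)(F)F
Why: Silyl triflate and a tertiary amine enolise the enone on the methyl side under kinetic control (O-silylation to the cross-conjugated 2-siloxydiene), leaving the (E)-propenyl unit untouched.

Step 2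
Reactants: 2 (E)-2-(triisopropylsilyloxy)penta-1,3-diene; 3 2-methoxy-5-methyl-1,4-benzoquinone
Product: 4 cis-fused adduct: ring B 7-methoxy-7-ene-5,9-dione, ring A 1-(triisopropylsilyloxy)-1-ene, 10β-methyl, 4β-H, 3α-methyl
Conditions: BINOL/TiCl2(OiPr)2 (20 mol%, preformed, ligand antipode chosen to give 4), toluene, −30 → 0 °C
Reagents that add atoms: none
Why: Diels–Alder reaction in which titanium is held between the methoxy oxygen and the neighbouring quinone carbonyl, so the methyl-bearing carbon of the other double bond is the electrophilic terminus and takes the nucleophilic CH2 end of the diene (C10–C11), while suprafacial endo addition gives the cis ring fusion and the BINOL ligand differentiates the quinone faces, fixing C10 and C4.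

Step 3
Reactants: 4 cis-fused adduct
Product: 5 5α-alcohol: C5 carbonyl of 4 reduced, hydroxyl α (on the side of ring A)
Conditions: NaBH4 (0.3 equiv), CeCl3·7H2O, MeOH/CH2Cl2, −78 °C
Reagents that add atoms: none
Why: Luche-type 1,2-reduction selects the C5 carbonyl, which is neither part of the vinylogous ester nor neopentyl, and hydride enters from the convex face of the cis-decalin (the face of the angular methyl), so the hydroxyl is α.

Step 4
Reactants: 5 5α-alcohol
Product: 6 5β-(4-nitrobenzoate): C5 inverted, C9 ketone and C7 methyl enol ether unchanged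
Conditions: 4-O2NC6H4CO2H, PPh3, DIAD, toluene, 0 °C → rt
Reagents that add atoms: 4-nitrobenzoic acid, OC(=O)c1ccc(cc1)[N+](=O)[O-]
Why: Mitsunobu esterification is an SN2 displacement of the oxyphosphonium ion, so the carboxylate enters from the open β face and C5 acquires the configuration needed for the later backside attack by C11.

Step 5
Reactants: 6 5β-(4-nitrobenzoate)
Product: 7 9α-alcohol: C9 carbonyl reduced, hydroxyl α (trans to the C10 methyl), C7=C8 methyl enol ether retained
Conditions: NaBH4, CeCl3·7H2O, MeOH, −40 → 0 °C; buffered work-up, used crude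
Reagents that add atoms: none
Why: Luche reduction adds hydride 1,2 to the vinylogous-ester carbonyl faster than to the aryl ester, and in the half-chair that keeps the 5β-ester pseudoequatorial the C10–C11 bond is pseudoaxial on the α face, so hydride arrives from the β face and the C9 hydroxyl is α, the C9 configuration of the target.

Step 6
Reactants: 7 9α-alcohol
Product: 8 9α-tert-butyldimethylsilyl ether of 7
Conditions: tBuMe2SiOTf, 2,6-lutidine, CH2Cl2, −78 °C
Reagents that add atoms: tert-butyldimethylsilyl triflate, CC(C)(C)[Si](C)(C)OS(=O)(=O)C(F)(F)F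
Why: Silyl triflate with 2,6-lutidine silylates even a neopentyl allylic alcohol at low temperature under buffered conditions that do not ionise the acid-sensitive 3-methoxyallylic system.

Step 7
Reactants: 8 9α-silyl ether
Product: 9 ring A enone: C1 ketone and C2=C3 (3-methyl); ring B unchanged (7-methoxy-7-ene, 5β-ester, 9α-silyloxy)
Conditions: Pd(OAc)2 (1.1 equiv), MeCN, rt
Reagents that add atoms: none
Why: Saegusa–Ito oxidation turns the silyl enol ether into an oxa-π-allyl palladium enolate that loses the C3 hydrogen, the only β-hydrogen available, while the methyl enol ether, which cannot pass its alkyl group to palladium, is expected to remain.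

Step 8
Reactants: 9 ring A enone
Product: 10 C7 dimethyl ketal: 7,7-dimethoxy, C8 now CH2, 5β-ester and 9α-silyloxy retained
Conditions: PPTS (cat.), dry MeOH, 0 °C → rt
Reagents that add atoms: methanol, CO
Why: Acid-catalysed addition of an alcohol to an enol ether (the chemistry of acetal protection) protonates C8 and traps the C7 oxocarbenium ion as the ketal, which masks the future C7 ketone in base-stable form and removes the allylic relationship that would make a C5 sulfonate ionisable.

Step 9
Reactants: 10 C7 dimethyl ketal
Product: 11 5β-alcohol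
Conditions: K2CO3 (cat.), MeOH, 0 °C
Reagents that add atoms: none
Why: Carbonate-catalysed transesterification cleaves the activated 4-nitrobenzoate under conditions too mild to epimerise C4 through the dienolate or to touch the silyl ether and the ketal.

Step 10
Reactants: 11 5β-alcohol
Product: 12 5β-tosylate
Conditions: TsCl, Et3N, Me3N·HCl (cat.), CH2Cl2, 0 °C
Reagents that add atoms: 4-toluenesulfonyl chloride, Cc1ccc(cc1)S(=O)(=O)Cl
Why: Amine-catalysed sulfonylation occurs at oxygen with retention at C5, and the tosylate formed has no antiperiplanar β-hydrogen (C7 is fully substituted, C4–H is cis), which closes the E2 pathway.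

Step 11
Reactants: 12 5β-tosylate
Product: 14 copaene-type tricyclic enone 7-dimethyl ketal 9-silyl ether, via lithium enolate 13 (not isolated)
Conditions: LiN(iPr)2 (1.1 equiv), THF, −78 °C; then DMPU, −78 → 23 °C
Reagents that add atoms: none
Why: Kinetic deprotonation of the enone at the α′ carbon C11 gives the cross-conjugated enolate, which in the conformer with the C10–C11 bond axial on ring B lies 1,3 to C5 and displaces the β-tosylate from the α face with inversion (intramolecular enolate alkylation, 4-exo-tet), giving the cyclobutane with the only C5/C11 configuration the tricycle allows, while O-alkylation would need a bridgehead enol ether and the absence of a proton source keeps the eliminating γ-dienolate from forming.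

Step 12
Reactants: 14 tricyclic ketal
Product: 15 copaene-type tricyclic 1,7-dione 9-silyl ether (C9 oxygen on the C11 side)
Conditions: PPTS, acetone/H2O, 40 °C
Reagents that add atoms: water, O
Why: Mild aqueous acid hydrolyses the now ordinary dialkyl ketal to the C7 ketone without cleaving the hindered secondary silyl ether or eliminating the β-silyloxy group.

Step 13
Reactants: 15 tricyclic 1,7-dione
Product: 16 C7 isopropenyl carbinol of the copaene-type tricycle (hydroxyl cis and isopropenyl trans to the C9 silyloxy group)
Conditions: CH2=C(CH3)MgBr (1.1 equiv), CeCl3 (anhydrous), THF, −78 °C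
Reagents that add atoms: isopropenylmagnesium bromide, CC(=C)[Mg]Br
Why: Isopropenylcerium dichloride adds 1,2 to the saturated, strained C7 ketone in preference to the conjugated C1 enone and without enolisation or β-elimination, approaching anti to the C9 silyloxy group, and the C7 configuration so set is erased again in step 14.

Step 14
Reactants: 16 C7 isopropenyl carbinol
Product: 17 longipin-2-ene-1,7-dione 9-tert-butyldimethylsilyl ether
Conditions: TsOH (anhydrous, 0.3 equiv), CH2Cl2, 0 → 23 °C
Reagents that add atoms: none
Why: Markovnikov protonation of the 1,1-disubstituted alkene gives the tertiary C6 cation beside the carbinol carbon, the C7–C5 bond shifts to C6 and the hydroxyl collapses to the C7 carbonyl (protio-semipinacol rearrangement). The closest known reaction type is the acid-promoted ring expansion of 1-isopropenylcycloalkanols to 2,2-dimethylcycloalkanones. The seven-membered ring arises by one-carbon enlargement of the six-membered ring C5–C7–C8–C9–C10–C11 through the 1,2-shift, not by an end-to-end closure, so the C5–C6 bond to the quaternary carbon is made without substitution at a neopentyl centre. No stereocentre is created: C5 migrates with retention, C7 becomes trigonal, and C4, C9, C10 and C11 are not involved. The step needs migration of C5 instead of C8 and protonation of the alkene instead of ionisation of the tertiary allylic hydroxyl; C5 is a secondary cyclobutyl carbon whose shift relieves the boat strain of the bicyclo[3.1.1] six-membered ring, C8 is a methylene deactivated by the C9 oxygen, and anhydrous acid in a non-ionising solvent at low temperature disfavours loss of water. Because the isopropenyl group lies anti to the C9 silyloxy group, the ether oxygen cannot trap the C6 cation.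

Step 15
Reactants: 17 longipinenedione silyl ether
Product: 18 9-hydroxylongipin-2-ene-1,7-dione
Conditions: HF·pyridine, THF, 0 °C → rt
Reagents that add atoms: none
Why: Fluoride cleaves the Si–O bond under slightly acidic conditions, which avoids the retro-aldol and β-elimination that a basic fluoride source could trigger in the β-hydroxy ketone.

Step 16
Reactants: 18 9-hydroxylongipin-2-ene-1,7-dione
Product: 19 7-hydroxy-9-isobutyryloxylongipin-2-en-1-one (C7 and C9 oxygens anti)
Conditions: SmI2 (0.3 equiv, premixed with the aldehyde), iPrCHO (8 equiv), THF, −10 °C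
Reagents that add atoms: isobutyraldehyde, CC(C)C=O
Why: In the Evans–Tishchenko reduction the samarium-bound hemiacetal of the C9 hydroxyl and isobutyraldehyde passes its hydride to the C7 carbonyl on the face of the C9 oxygen, so the new C7 hydroxyl is 1,3-anti and the C9 oxygen emerges as the isobutyrate, while premixing ensures that only trivalent samarium meets the enone.

Step 17
Reactants: 19 7-hydroxy-9-isobutyrate
Product: 20 target CNP0214356.1 (9-isobutyryloxy-7-methacryloyloxylongipin-2-en-1-one)
Conditions: CH2=C(CH3)COCl, Et3N, DMAP (cat.), CH2Cl2, 0 °C → rt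
Reagents that add atoms: methacryloyl chloride, CC(=C)C(=O)Cl
Why: DMAP-catalysed acylation with the acid chloride esterifies the remaining hindered secondary hydroxyl at C7 without touching any stereocentre.

**Compound list**
1 | (E)-pent-3-en-2-one | C/C=C/C(C)=O | starting material
2 | (E)-2-(triisopropylsilyloxy)penta-1,3-diene | C/C=C/C(=C)O[Si](C(C)C)(C(C)C)C(C)C | intermediate
3 | 2-methoxy-5-methyl-1,4-benzoquinone | COC1=CC(=O)C(C)=CC1=O | starting material
4 | cis-fused Diels–Alder adduct (7-methoxy-7-ene-5,9-dione; 1-triisopropylsilyloxy-1-ene; 10β-Me, 4β-H, 3α-Me) | COC1=CC(=O)[C@@]2(C)CC(O[Si](C(C)C)(C(C)C)C(C)C)=C[C@@H](C)[C@H]2C1=O | intermediate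
5 | 5α-alcohol of 4 | COC1=CC(=O)[C@@]2(C)CC(O[Si](C(C)C)(C(C)C)C(C)C)=C[C@@H](C)[C@H]2[C@H]1O | intermediate
6 | 5β-(4-nitrobenzoate) | COC1=CC(=O)[C@@]2(C)CC(O[Si](C(C)C)(C(C)C)C(C)C)=C[C@@H](C)[C@H]2[C@@H]1OC(=O)c1ccc(cc1)[N+](=O)[O-] | intermediate
7 | 9α-alcohol (C7=C8 methyl enol ether, 5β-ester) | COC1=C[C@@H](O)[C@@]2(C)CC(O[Si](C(C)C)(C(C)C)C(C)C)=C[C@@H](C)[C@H]2[C@@H]1OC(=O)c1ccc(cc1)[N+](=O)[O-] | intermediate
8 | 9α-tert-butyldimethylsilyl ether of 7 | COC1=C[C@@H](O[Si](C)(C)C(C)(C)C)[C@@]2(C)CC(O[Si](C(C)C)(C(C)C)C(C)C)=C[C@@H](C)[C@H]2[C@@H]1OC(=O)c1ccc(cc1)[N+](=O)[O-] | intermediate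
9 | ring A enone (C1 ketone, C2=C3; 7-methoxy-7-ene, 5β-ester, 9α-silyloxy) | COC1=C[C@@H](O[Si](C)(C)C(C)(C)C)[C@@]2(C)CC(=O)C=C(C)[C@H]2[C@@H]1OC(=O)c1ccc(cc1)[N+](=O)[O-] | intermediate
10 | C7 dimethyl ketal of 9 | COC1(OC)C[C@@H](O[Si](C)(C)C(C)(C)C)[C@@]2(C)CC(=O)C=C(C)[C@H]2[C@@H]1OC(=O)c1ccc(cc1)[N+](=O)[O-] | intermediate
11 | 5β-alcohol | COC1(OC)C[C@@H](O[Si](C)(C)C(C)(C)C)[C@@]2(C)CC(=O)C=C(C)[C@H]2[C@@H]1O | intermediate
12 | 5β-tosylate | COC1(OC)C[C@@H](O[Si](C)(C)C(C)(C)C)[C@@]2(C)CC(=O)C=C(C)[C@H]2[C@@H]1OS(=O)(=O)c1ccc(C)cc1 | intermediate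
13 | lithium C1–C11 enolate of 12 (not isolated) | COC1(OC)C[C@@H](O[Si](C)(C)C(C)(C)C)[C@@]2(C)C=C([O-])C=C(C)[C@H]2[C@@H]1OS(=O)(=O)c1ccc(C)cc1.[Li+] | intermediate
14 | copaene-type tricyclic enone, 7,7-dimethoxy, 9-silyloxy (C9 oxygen on the C11 side) | COC1(OC)C[C@@H](O[Si](C)(C)C(C)(C)C)[C@@]2(C)[C@@H]3C(=O)C=C(C)[C@H]2[C@@H]31 | intermediate
15 | copaene-type tricyclic 1,7-dione 9-silyl ether | O=C1C[C@@H](O[Si](C)(C)C(C)(C)C)[C@@]2(C)[C@@H]3C(=O)C=C(C)[C@H]2[C@@H]31 | intermediate
16 | C7 isopropenyl carbinol (OH cis to the C9 silyloxy group) | C=C(C)[C@]1(O)C[C@@H](O[Si](C)(C)C(C)(C)C)[C@@]2(C)[C@@H]3C(=O)C=C(C)[C@H]2[C@@H]31 | intermediate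
17 | longipin-2-ene-1,7-dione 9-tert-butyldimethylsilyl ether | O=C1C[C@@H](O[Si](C)(C)C(C)(C)C)[C@@]2(C)[C@@H]3C(=O)C=C(C)[C@H]2[C@@H]3C1(C)C | intermediate
18 | 9-hydroxylongipin-2-ene-1,7-dione | O=C1C[C@@H](O)[C@@]2(C)[C@@H]3C(=O)C=C(C)[C@H]2[C@@H]3C1(C)C | intermediate
19 | 7-hydroxy-9-isobutyryloxylongipin-2-en-1-one (7,9-anti) | O[C@@H]1C[C@@H](OC(=O)C(C)C)[C@@]2(C)[C@@H]3C(=O)C=C(C)[C@H]2[C@@H]3C1(C)C | intermediate
20 | CNP0214356.1, 9-isobutyryloxy-7-methacryloyloxylongipin-2-en-1-one | C=C(C)C(=O)O[C@@H]1C[C@@H](OC(=O)C(C)C)[C@@]2(C)[C@@H]3C(=O)C=C(C)[C@H]2[C@@H]3C1(C)C | target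

**Count and risks**
Total: 17 steps. Longest linear sequence: 17 steps (from 1; quinone 3 enters at step 2).

Steps most likely to fail:

1. Step 14 (ring expansion). Loss of water from the tertiary allylic carbinol can compete with protonation of the alkene, and a cation at C7, sitting next to the cyclobutane, can start a skeletal rearrangement. Migration of C8 and acid-induced elimination of the silyloxy group are lesser risks. The fallback sets out from 15 and returns at 17. 2-Lithio-2-(methylseleno)propane, made from 2,2-bis(methylseleno)propane and nBuLi in THF at −78 °C, is added to the C7 ketone of 15 to give the β-hydroxy selenide F1. AgBF4 on Al2O3 in CH2Cl2 then turns selenium into a leaving group, and C5 shifts onto C6 as it departs. This gives 17 with no allylic alcohol in the substrate.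

2. Step 11 (cyclobutane closure). Proton transfer may convert the α′ enolate into the extended dienolate, which expels the tosylate across the π system, or the displacement at the hindered C5 may be too slow at temperatures the kinetic enolate tolerates. The fallback sets out from 12 and returns at 14. Hydrogenation of the C2=C3 bond (H2, Pd/C, EtOAc) gives the saturated keto tosylate F2. KOtBu in tBuOH/THF at 40–60 °C equilibrates the two enolates; only the C11 enolate can reach the back side of C5, and no elimination path exists, so the saturated tricyclic ketal F3 results. C11 is now a bridgehead, so LiN(iPr)2/Me3SiCl gives only the C1–C2 trimethylsilyl enol ether F4, and Saegusa–Ito oxidation (Pd(OAc)2, MeCN) returns to 14.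

3. Step 2 (cycloaddition). Enantioselectivity or turnover may be poor when the quaternary C10 centre forms under the chiral titanium Lewis acid. The fallback sets out from 2 and 3 and returns at 5. The uncatalysed cycloaddition (toluene, 60 °C) has the same orientation and gives 4 together with the enantiomeric adduct F5. Reduction as in step 3 gives 5 and the enantiomeric alcohol F6. Esterification with (R)-2-methoxy-2-phenylacetic acid (DCC, DMAP) gives the wanted mandelate F7 and the unwanted mandelate F8, which are separated by chromatography. K2CO3 in MeOH at 0 °C cleaves F7 back to enantiopure 5.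

Further compounds
F1 | step 14 | β-hydroxy selenide: C7 (2-methylseleno-2-propyl) carbinol of the tricyclic dione | C[Se]C(C)(C)[C@]1(O)C[C@@H](O[Si](C)(C)C(C)(C)C)[C@@]2(C)[C@@H]3C(=O)C=C(C)[C@H]2[C@@H]31
F2 | step 11 | saturated keto tosylate (2,3-dihydro-12, 3α-methyl) | COC1(OC)C[C@@H](O[Si](C)(C)C(C)(C)C)[C@@]2(C)CC(=O)C[C@@H](C)[C@H]2[C@@H]1OS(=O)(=O)c1ccc(C)cc1
F3 | step 11 | saturated tricyclic ketal (2,3-dihydro-14) | COC1(OC)C[C@@H](O[Si](C)(C)C(C)(C)C)[C@@]2(C)[C@@H]3C(=O)C[C@@H](C)[C@H]2[C@@H]31
F4 | step 11 | C1–C2 trimethylsilyl enol ether of F3 | COC1(OC)C[C@@H](O[Si](C)(C)C(C)(C)C)[C@@]2(C)[C@@H]3C(O[Si](C)(C)C)=C[C@@H](C)[C@H]2[C@@H]31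
F5 | step 2 | enantiomer of adduct 4 | COC1=CC(=O)[C@]2(C)CC(O[Si](C(C)C)(C(C)C)C(C)C)=C[C@H](C)[C@@H]2C1=O
F6 | step 2 | enantiomer of alcohol 5 | COC1=CC(=O)[C@]2(C)CC(O[Si](C(C)C)(C(C)C)C(C)C)=C[C@H](C)[C@@H]2[C@@H]1O
F7 | step 2 | (R)-2-methoxy-2-phenylacetate of 5 | COC1=CC(=O)[C@@]2(C)CC(O[Si](C(C)C)(C(C)C)C(C)C)=C[C@@H](C)[C@H]2[C@H]1OC(=O)[C@H](OC)c1ccccc1
F8 | step 2 | (R)-2-methoxy-2-phenylacetate of the enantiomer of 5 | COC1=CC(=O)[C@]2(C)CC(O[Si](C(C)C)(C(C)C)C(C)C)=C[C@H](C)[C@@H]2[C@@H]1OC(=O)[C@H](OC)c1ccccc1
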